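All runs are simulated for an exercise.

The meeting opened on a ratio: one chemist wanted the time of a feed divided by the half-life of D before anyone spoke of yields. The chair first laid out the flasks, the earlier runs and the questions.

| flask | D | L | remark | time |
|---|---|---|---|---|
| south-east | 13 mM | 1.3 equiv | run made earlier |  |
| west | 26 mM | 1.3 equiv | run made earlier |  |
| dawn | 13 mM (fed, over 1.0 h) | 1.30 equiv | all else is in the flask from the start; the feed brings no volume worth counting | 2.5 h |
| winter | 13 mM | 1.30 equiv | everything together at the start | 2.5 h |
| autumn | 13 mM (in portions, 2, over 1.0 h) | 1.30 equiv | first portion at the start, last at 1.0 h | 2.5 h |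
| summer | 13 mM | 1.30 equiv (fed, over 1.0 h) | all else is in the flask from the start; the feed brings no volume worth counting | 2.5 h |

south-east run (percent of the D charged)

| time / h | X / % | D / % |
|---|---|---|
| 0.200 | 28 | 29 |
| 0.333 | 35 | 12 |
| 0.500 | 38 | 4 |
| 0.833 | 33 | 1 |
| 1.50 | 26 | 0 |
| 2.50 | 28 | 1 |

west run (percent of the D charged)

| time / min | X / % | D / % |
|---|---|---|
| 4.00 | 11 | 68 |
| 6.00 | 20 | 53 |
| 10.0 | 26 | 37 |
| 15.0 | 30 | 22 |
| 25.0 | 35 | 5 |
| 50.0 | 25 | 0 |

(standard deviation of a reading: 2 percentage points)

- the flask with the highest amount of X, in percent of the D charged ("all alike" if they lie within 1.5 percentage points) (dawn / winter / autumn / summer / all alike)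
- final X, as a percentage of the D charged, in dawn
- final X, as a percentage of the D charged, in winter
- final X, as a percentage of the D charged, in autumn
- final X, as a percentage of the D charged, in summer



The first chemist read the half-life of D from the west run, where D stood at 37% after 10.0 min, which gives 0.116 h. The south-east run, at half that charge, gave 0.112 h from its first reading, so she treated the loss of D as first order.

She then reported 8.61 for the feed count, the number of half-lives of D that fit inside one feed. Because the half-life is far shorter than the feed, she argued, D in dawn leaves about as fast as it arrives, which is the usual quasi-steady state. The amount standing in dawn is then the feed rate times the mean lifetime of D, 0.168 h. The feed brings the whole charge in 1.0 h, so she expected 16.8% of the charge as D at the end of the feed. She stressed that this figure concerned D and gave no number for X.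

A second chemist pointed out that neither run had read L, and that both had scaled it with D.

The one who made the forecast replied that “the final X does not depend on dosing”. He entered 27% for dawn (23% to 32%), 27% for winter (25% to 29%), 27% for autumn (24% to 30%) and 27% for summer (22% to 33%), and answered all alike.

Summer, where L was fed, gave the highest X at 48.6%, against 26.3% in winter, 18.5% in autumn and 11.1% in dawn.

    D → Z (k = 0.0960 min⁻¹)
    L + Z → X (k = 16.0 M⁻¹ min⁻¹)
    X ⇌ E (K = 0.700, k = 0.0110 min⁻¹)
    2 L → G (k = 6.40 M⁻¹ min⁻¹)
    L → Q (k = 0.00810 min⁻¹)
    Z → J (k = 0.00670 min⁻¹)

At 2.50 h, dawn held more G than summer, 6.63 mM against 2.38 mM. At the end of its feed, at 1.00 h, dawn held 17.3% as D, where the count had given 16.8%. Summer had all its D from the start, so the same 8.61 half-lives reckon to 0.257% of D at 1.00 h, and summer held 0.315%.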